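**Retrosynthetic overview**
1. Target 20 ⇐ spiro acetyl-trione 17 by gem-diprenylation of its only free ring carbon (last step).
2. The acylphloroglucinol ring is not alkylated onto the terpenoid. It is grown last on a pre-formed quaternary carbon by Claisen closure of triacylmethane 16 onto an axial ester, after the spiro stereocentre is fixed by hydrolysing only the equatorial ester of gem-diester 12.
3. Spiro-cyclohexane/trans-hydrindane 10 ⇐ one-pot [5+1] double alkylation of dimethyl malonate with the C10 bis-electrophile 7; the six-ring carbinol comes from a hydration steered by the axial ester.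
4. Cyclopentane 5 (ring-fusion and five-ring carbinol centres) ⇐ (R)-limonene oxide by glycol cleavage and intramolecular aldol.
5. Ring order: cyclopentane → spiro cyclohexane → trione ring.

Assumption: the target SMILES shows one enol tautomer of the acetyl-trione and all tautomers are treated as one compound; commercial (+)-limonene oxide is taken as the (4R) cis/trans mixture. Locants in names follow octahydroindene numbering (C3 five-ring carbinol, C5 spiro carbon, C7 six-ring carbinol).

**Route**

Step 1
Reactants: 1 (4R)-limonene 1,2-oxide (cis/trans mixture)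
Product: 3 (3R)-6-oxo-3-(prop-1-en-2-yl)heptanal, via limonene-1,2-diol 2 (not isolated)
Conditions: H5IO6 (1.1 equiv), THF/H2O, 0 → 25 °C
Reagents that add atoms: water, O
Why: Acid-mediated epoxide hydration followed by Malaprade glycol cleavage turns both epoxide diastereomers into the same keto aldehyde, and the isopropenyl-bearing stereocentre of (R)-limonene is carried through untouched.

Step 2
Reactants: 3 (3R)-6-oxo-3-(prop-1-en-2-yl)heptanal
Product: 5 (1R,2R,3R)-2-(hydroxymethyl)-1-methyl-3-(prop-1-en-2-yl)cyclopentan-1-ol, via cyclopentane aldol 4 (not isolated)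
Conditions: pyrrolidine (10 mol %), AcOH (10 mol %), CH2Cl2, 0 °C, 2 h; aq. NH4Cl wash; then MeOH, NaBH4, −20 °C
Reagents that add atoms: none
Why: The amine-catalysed intramolecular enamine aldol addition (5-enolexo aldolisation, stopped before dehydration) is reversible and the formyl-bearing carbon is epimerisable, so it should settle on the all-trans aldol (methyl trans to formyl, formyl trans to isopropenyl, hydroxyl cis to formyl and hydrogen-bonded), which NaBH4 then freezes as the diol.

Step 3
Reactants: 5 (1R,2R,3R)-2-(hydroxymethyl)-1-methyl-3-(prop-1-en-2-yl)cyclopentan-1-ol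
Product: 6 [(1R,2R,5R)-2-hydroxy-2-methyl-5-(prop-1-en-2-yl)cyclopentyl]methyl 4-methylbenzenesulfonate
Conditions: TsCl (1.05 equiv), pyridine, DMAP (cat.), CH2Cl2, 0 °C
Reagents that add atoms: p-toluenesulfonyl chloride, Cc1ccc(cc1)S(Cl)(=O)=O
Why: Chemoselective tosylation of the primary hydroxyl over the tertiary one creates the first electrophilic carbon without touching a stereocentre.

Step 4
Reactants: 6 [(1R,2R,5R)-2-hydroxy-2-methyl-5-(prop-1-en-2-yl)cyclopentyl]methyl 4-methylbenzenesulfonate
Product: 7 [(1R,2R,5R)-5-(3-chloroprop-1-en-2-yl)-2-hydroxy-2-methylcyclopentyl]methyl 4-methylbenzenesulfonate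
Conditions: Ca(OCl)2, solid CO2, CH2Cl2/H2O, 0 °C
Reagents that add atoms: Ca(OCl)2 (calcium hypochlorite), [Ca+2].[O-]Cl.[O-]Cl
Why: Ene-type allylic chlorination by HOCl shifts the double bond to give the 2-(chloromethyl)allyl group, which is the second electrophilic carbon, while the new exocyclic CH2 is kept as the future methyl; no stereocentre is affected.

Step 5
Reactants: 7 [(1R,2R,5R)-5-(3-chloroprop-1-en-2-yl)-2-hydroxy-2-methylcyclopentyl]methyl 4-methylbenzenesulfonate; 8 dimethyl malonate
Product: 10 dimethyl (3R,3aS,7aR)-3-hydroxy-3-methyl-7-methylideneoctahydro-5H-indene-5,5-dicarboxylate, via allylated malonate 9 (not isolated)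
Conditions: 8 (1.05 equiv), Cs2CO3 (3 equiv), DMF (0.02 M), 25 °C then 70 °C
Reagents that add atoms: dimethyl malonate 8, COC(=O)CC(=O)OC
Why: Double malonate alkylation ([5+1] spiroannulation) proceeds by fast intermolecular allylic SN2 and then 6-exo-tet displacement of the tosylate, which closes the six-membered ring onto the trans-1,2-disubstituted cyclopentane and so gives the trans-hydrindane with the quaternary carbon in place but not yet stereogenic.

Step 6
Reactants: 10 dimethyl (3R,3aS,7aR)-3-hydroxy-3-methyl-7-methylideneoctahydro-5H-indene-5,5-dicarboxylate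
Product: 12 dimethyl (3R,3aS,7R,7aR)-3,7-dihydroxy-3,7-dimethyloctahydro-5H-indene-5,5-dicarboxylate, via tertiary hydroperoxide 11 (not isolated)
Conditions: Mn(dpm)3 (5 mol %), PhSiH3, O2 (1 atm), iPrOH/CH2Cl2, 0 °C; then PPh3
Reagents that add atoms: dioxygen, O=O
Why: In this Mukaiyama hydration (hydrogen-atom-transfer Markovnikov hydration) the tertiary ring radical should be trapped by O2 from the equatorial face because the axial ester on the 1,3-related quaternary carbon blocks the axial face, which gives the equatorial hydroxyl and axial methyl of the target.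

Step 7
Reactants: 12 dimethyl (3R,3aS,7R,7aR)-3,7-dihydroxy-3,7-dimethyloctahydro-5H-indene-5,5-dicarboxylate
Product: 13 (3R,3aS,5S,7R,7aR)-3,7-dihydroxy-5-(methoxycarbonyl)-3,7-dimethyloctahydro-1H-indene-5-carboxylic acid (CO2H equatorial and CO2Me axial)
Conditions: LiOH·H2O (1.5 equiv), THF/MeOH/H2O, 25 °C; then 1 M HCl to pH 3
Reagents that add atoms: LiOH (lithium hydroxide), [Li+].[OH-]
Why: In this diastereotopic-group-selective saponification, hydroxide attacks only the equatorial ester because the axial one is screened by the syn-axial methyl, and this choice turns the quaternary carbon into a stereocentre of defined configuration.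

Step 8
Reactants: 13 (3R,3aS,5S,7R,7aR)-3,7-dihydroxy-5-(methoxycarbonyl)-3,7-dimethyloctahydro-1H-indene-5-carboxylic acid; 14 acetylacetone
Product: 16 methyl (3R,3aS,5S,7R,7aR)-5-(2-acetyl-3-oxobutanoyl)-3,7-dihydroxy-3,7-dimethyloctahydro-1H-indene-5-carboxylate, via acyl fluoride 15 (not isolated)
Conditions: cyanuric fluoride (0.5 equiv), pyridine, CH2Cl2, −10 °C; then 14 (3 equiv), MgCl2 (1.5 equiv), Et3N (4 equiv), MeCN, 0 → 25 °C; 1 M HCl work-up
Reagents that add atoms: acetylacetone 14, CC(=O)CC(C)=O; cyanuric fluoride, Fc1nc(F)nc(F)n1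
Why: Acyl fluoride formation followed by magnesium-enolate C-acylation (Rathke-type) of acetylacetone at its central carbon puts the triacylmethane on the equatorial carbonyl, with the spiro configuration retained and neither tertiary hydroxyl able to reach the acyl group.

Step 9
Reactants: 16 methyl (3R,3aS,5S,7R,7aR)-5-(2-acetyl-3-oxobutanoyl)-3,7-dihydroxy-3,7-dimethyloctahydro-1H-indene-5-carboxylate
Product: 17 spiro acetyl-trione 3'-acetyl-3,7-dihydroxy-3,7-dimethyloctahydrospiro[indene-5,1'-cyclohexane]-2',4',6'-trione (enol tautomers; hydrindane centres as in 13; the ring carbonyl next to the ring CH2 is axial)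
Conditions: LiN(iPr)2 (5 equiv), THF, −78 → 0 °C; 1 M HCl
Reagents that add atoms: none
Why: In this dianion Claisen (Dieckmann-type, polyketide-like) cyclisation an acetyl methyl carbanion attacks the axial ester from the side away from the cyclohexane, so the CH2-flanked carbonyl of the new enolised trione ring is the axial one and the acetyl-bearing carbon sits next to the equatorial carbonyl, as in the target.

Step 10
Reactants: 17 spiro acetyl-trione; 18 prenyl bromide (1-bromo-3-methylbut-2-ene)
Product: 20 target CNP0266834.2, via monoprenyl trione 19 (not isolated)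
Conditions: NaOMe (2.5 equiv), 18 (2.3 equiv), MeOH, 0 → 25 °C; aq. NH4Cl
Reagents that add atoms: prenyl bromide 18, CC(C)=CCBr
Why: Base-mediated double C-alkylation (Riedl-type lupulone prenylation) at the only remaining nucleophilic ring carbon between two carbonyls gives the gem-diprenyl carbon without creating or disturbing any stereocentre.

**Compound list**
1 | (4R)-limonene 1,2-oxide, (4R)-1-methyl-4-(prop-1-en-2-yl)-7-oxabicyclo[4.1.0]heptane, cis/trans mixture | CC(=C)[C@@H]1CCC2(C)OC2C1 | starting material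
2 | (1S,2S,4R)-1-methyl-4-(prop-1-en-2-yl)cyclohexane-1,2-diol | CC(=C)[C@@H]1CC[C@](C)(O)[C@@H](O)C1 | intermediate
3 | (3R)-6-oxo-3-(prop-1-en-2-yl)heptanal | CC(=O)CC[C@H](CC=O)C(C)=C | intermediate
4 | (1S,2R,5R)-2-hydroxy-2-methyl-5-(prop-1-en-2-yl)cyclopentane-1-carbaldehyde | O=C[C@H]1[C@@H](CC[C@@]1(C)O)C(C)=C | intermediate
5 | (1R,2R,3R)-2-(hydroxymethyl)-1-methyl-3-(prop-1-en-2-yl)cyclopentan-1-ol | OC[C@H]1[C@@H](CC[C@@]1(C)O)C(C)=C | intermediate
6 | [(1R,2R,5R)-2-hydroxy-2-methyl-5-(prop-1-en-2-yl)cyclopentyl]methyl 4-methylbenzenesulfonate | Cc1ccc(cc1)S(=O)(=O)OC[C@H]1[C@@H](CC[C@@]1(C)O)C(C)=C | intermediate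
7 | [(1R,2R,5R)-5-(3-chloroprop-1-en-2-yl)-2-hydroxy-2-methylcyclopentyl]methyl 4-methylbenzenesulfonate | Cc1ccc(cc1)S(=O)(=O)OC[C@H]1[C@@H](CC[C@@]1(C)O)C(=C)CCl | intermediate
8 | dimethyl malonate | COC(=O)CC(=O)OC | starting material
9 | dimethyl 2-{2-[(1R,2R,3R)-3-hydroxy-3-methyl-2-(tosyloxymethyl)cyclopentyl]prop-2-en-1-yl}malonate | Cc1ccc(cc1)S(=O)(=O)OC[C@H]1[C@@H](CC[C@@]1(C)O)C(=C)CC(C(=O)OC)C(=O)OC | intermediate
10 | dimethyl (3R,3aS,7aR)-3-hydroxy-3-methyl-7-methylideneoctahydro-5H-indene-5,5-dicarboxylate (trans-fused) | COC(=O)C1(C(=O)OC)C[C@H]2[C@@H](CC[C@@]2(C)O)C(=C)C1 | intermediate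
11 | dimethyl (3R,3aS,7R,7aR)-7-hydroperoxy-3-hydroxy-3,7-dimethyloctahydro-5H-indene-5,5-dicarboxylate | COC(=O)C1(C(=O)OC)C[C@H]2[C@@H](CC[C@@]2(C)O)[C@](C)(OO)C1 | intermediate
12 | dimethyl (3R,3aS,7R,7aR)-3,7-dihydroxy-3,7-dimethyloctahydro-5H-indene-5,5-dicarboxylate (C7 hydroxyl equatorial, C7 methyl axial) | COC(=O)C1(C(=O)OC)C[C@H]2[C@@H](CC[C@@]2(C)O)[C@](C)(O)C1 | intermediate
13 | (3R,3aS,5S,7R,7aR)-3,7-dihydroxy-5-(methoxycarbonyl)-3,7-dimethyloctahydro-1H-indene-5-carboxylic acid (acid equatorial, ester axial) | COC(=O)[C@]1(C[C@H]2[C@@H](CC[C@@]2(C)O)[C@](C)(O)C1)C(=O)O | intermediate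
14 | acetylacetone (pentane-2,4-dione) | CC(=O)CC(C)=O | starting material
15 | methyl (3R,3aS,5R,7R,7aR)-5-(fluorocarbonyl)-3,7-dihydroxy-3,7-dimethyloctahydro-1H-indene-5-carboxylate | COC(=O)[C@]1(C[C@H]2[C@@H](CC[C@@]2(C)O)[C@](C)(O)C1)C(F)=O | intermediate
16 | methyl (3R,3aS,5S,7R,7aR)-5-(2-acetyl-3-oxobutanoyl)-3,7-dihydroxy-3,7-dimethyloctahydro-1H-indene-5-carboxylate | COC(=O)[C@]1(C[C@H]2[C@@H](CC[C@@]2(C)O)[C@](C)(O)C1)C(=O)C(C(C)=O)C(C)=O | intermediate
17 | (3R,3aS,5R,7R,7aR)-3'-acetyl-3,7-dihydroxy-3,7-dimethyloctahydrospiro[indene-5,1'-cyclohexane]-2',4',6'-trione, drawn as one enol tautomer | CC(=O)C1=C(O)CC(=O)[C@]2(C[C@H]3[C@@H](CC[C@@]3(C)O)[C@](C)(O)C2)C1=O | intermediate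
18 | prenyl bromide (1-bromo-3-methylbut-2-ene) | CC(C)=CCBr | starting material
19 | 5'-monoprenyl derivative of 17 (prenyl-bearing carbon enolisable, configuration not fixed) | CC(=O)C1=C(O)C(CC=C(C)C)C(=O)[C@]2(C[C@H]3[C@@H](CC[C@@]3(C)O)[C@](C)(O)C2)C1=O | intermediate
20 | CNP0266834.2, (3R,3aS,5R,7R,7aR)-3'-acetyl-3,7-dihydroxy-3,7-dimethyl-5',5'-bis(3-methylbut-2-enyl)octahydrospiro[indene-5,1'-cyclohexane]-2',4',6'-trione, enol form as given | CC(=O)C1=C(O)C(CC=C(C)C)(CC=C(C)C)C(=O)[C@]2(C[C@H]3[C@@H](CC[C@@]3(C)O)[C@](C)(O)C2)C1=O | target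

**Step count and risks**

Total steps: 10. Longest linear sequence: 10 (from 1; compounds 8, 14 and 18 are commercial).

Step 2 is the first risk: the aldol may run on to the dehydrated enal or give the wrong carbinol epimer. The fallback sets out from 3 and deliberately drives the condensation (piperidine, AcOH, benzene, reflux) to the known enal (S)-2-methyl-5-(prop-1-en-2-yl)cyclopent-1-ene-1-carbaldehyde F1. Alkaline H2O2 (Weitz–Scheffer epoxidation, oxygen delivered anti to the isopropenyl group) then gives the epoxy aldehyde 5-methyl-2-(prop-1-en-2-yl)-6-oxabicyclo[3.1.0]hexane-1-carbaldehyde F2. SmI2 in THF/MeOH at −78 °C cleaves the C–O bond next to the carbonyl, the formyl-bearing carbon equilibrates to trans, and the route is rejoined at 4, which is reduced to 5 as before. Here the carbinol configuration comes from the face of epoxidation, not from aldol equilibration.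

Step 6 is the second risk: oxygen trapping of the ring radical may not be selective enough for the equatorial face. The fallback sets out from 10 and replaces the radical hydration by a polar sequence. mCPBA epoxidises the exocyclic alkene from the equatorial side (the axial ester blocks the other face) to give the spiro-epoxide dimethyl 3-hydroxy-3-methyloctahydrospiro[indene-7,2'-oxirane]-5,5-dicarboxylate F3. PhSNa in MeOH opens it at the CH2 to the hydroxy sulfide dimethyl 3,7-dihydroxy-3-methyl-7-[(phenylsulfanyl)methyl]octahydro-5H-indene-5,5-dicarboxylate F4. Raney Ni in EtOH removes sulfur and the route is rejoined at 12.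

Step 8 is the third risk: C-acylation of acetylacetone by the hindered acyl fluoride may be slow or go on oxygen. The fallback sets out from 12 and reverses the order of bond formation. Lithium acetone enolate (acetone, LiN(iPr)2, THF, −78 → 0 °C) undergoes a crossed Claisen condensation at the more accessible equatorial ester to give the β-diketone methyl (3R,3aS,5S,7R,7aR)-3,7-dihydroxy-3,7-dimethyl-5-(3-oxobutanoyl)octahydro-1H-indene-5-carboxylate F5. Its central carbon is then C-acetylated with the small electrophile AcCl (MgCl2, pyridine, CH2Cl2) and the route is rejoined at 16.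

**Further compounds**
F1 | step 2 | (S)-2-methyl-5-(prop-1-en-2-yl)cyclopent-1-ene-1-carbaldehyde | O=CC1=C(C)CC[C@H]1C(C)=C
F2 | step 2 | 5-methyl-2-(prop-1-en-2-yl)-6-oxabicyclo[3.1.0]hexane-1-carbaldehyde, epoxide oxygen trans to isopropenyl | O=C[C@@]12O[C@]1(C)CC[C@H]2C(C)=C
F3 | step 6 | dimethyl 3-hydroxy-3-methyloctahydrospiro[indene-7,2'-oxirane]-5,5-dicarboxylate, epoxide oxygen equatorial | COC(=O)C1(C(=O)OC)C[C@H]2[C@@H](CC[C@@]2(C)O)[C@@]3(CO3)C1
F4 | step 6 | dimethyl 3,7-dihydroxy-3-methyl-7-[(phenylsulfanyl)methyl]octahydro-5H-indene-5,5-dicarboxylate, C7 hydroxyl equatorial | COC(=O)C1(C(=O)OC)C[C@H]2[C@@H](CC[C@@]2(C)O)[C@](CSc3ccccc3)(O)C1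
F5 | step 8 | methyl (3R,3aS,5S,7R,7aR)-3,7-dihydroxy-3,7-dimethyl-5-(3-oxobutanoyl)octahydro-1H-indene-5-carboxylate | COC(=O)[C@]1(C[C@H]2[C@@H](CC[C@@]2(C)O)[C@](C)(O)C1)C(=O)CC(C)=O
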